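**Retrosynthetic overview**

1. Last disconnection: the pyran C2–O1 bond (aryl ether C–O). The target opens to an acyclic tertiary allylic alcohol carrying a 2,4-dihydroxy-5-acetylphenyl group; closing this bond is the final step and sets C2 as (R).
2. Styrene C4–C4a bond: Heck coupling of 5-bromo-2,4-dihydroxyacetophenone with a terminal vinyl carbinol. The bromine position (ortho to the free OH, para to the chelated OH) fixes the linear 6-acetyl-7-hydroxy pattern.
3. Ester side: the CH2–O bond of the vinyl carbinol ester comes from the ferulic acid carboxylate and racemic 2-methyl-2-vinyloxirane.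
4. Ring order: both benzene rings are bought; the pyran ring is the only ring made, in the last step. No protecting groups.

**Assumptions:** 2-methyl-2-vinyloxirane and 5-bromo-2,4-dihydroxyacetophenone are bought as catalogue compounds. The sense of induction of the new step 3 cannot be predicted with certainty; the (R)-catalyst is written, and its mirror image is used instead if the first run gives the (S)-chromene.

**Route**

Step 1
Reactants: 1 (E)-ferulic acid [(E)-3-(4-hydroxy-3-methoxyphenyl)prop-2-enoic acid]; 2 racemic 2-methyl-2-vinyloxirane
Product: 3 racemic 2-hydroxy-2-methylbut-3-en-1-yl (E)-3-(4-hydroxy-3-methoxyphenyl)prop-2-enoate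
Conditions: 1 (1.3 equiv), 2 (1.0 equiv), Cs2CO3 (0.15 equiv), DMF, 70 °C, sealed tube, 16 h; aq. NaHCO3 wash removes excess 1
Reagents that add atoms: none
Why: Base-catalysed addition of a carboxylic acid to an epoxide (SN2 ring opening): with substoichiometric base only the carboxylic acid (pKa about 4.5) is ionised while the phenol (pKa about 10) stays protonated, and the carboxylate attacks the unhindered CH2 of the 2,2-disubstituted epoxide to give the primary ester and tertiary alcohol; the carbinol centre is racemic, which does not matter because it is erased in step 3.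

Step 2
Reactants: 3 racemic 2-hydroxy-2-methylbut-3-en-1-yl (E)-3-(4-hydroxy-3-methoxyphenyl)prop-2-enoate (1.2 equiv); 4 1-(5-bromo-2,4-dihydroxyphenyl)ethan-1-one (5-bromo-2,4-dihydroxyacetophenone)
Product: 5 racemic (E)-4-(5-acetyl-2,4-dihydroxyphenyl)-2-hydroxy-2-methylbut-3-en-1-yl (E)-3-(4-hydroxy-3-methoxyphenyl)prop-2-enoate
Conditions: Pd(OAc)2 (5 mol %), P(o-tol)3 (10 mol %), NaHCO3 (2.5 equiv), DMF, 95 °C, Ar; work-up at pH 7, chromatography on Et3N-deactivated silica, product used promptly
Reagents that add atoms: none
Why: Mizoroki–Heck reaction: the aryl–palladium species adds to the terminal monosubstituted alkene of 3 (the conjugated 1,2-disubstituted ferulate alkene is far slower), the carbinol carbon bears no hydrogen so β-hydride elimination can only give the (E)-styrene, and the bicarbonate keeps the medium non-acidic so the tertiary allylic alcohol is not ionised and no racemic chromene forms.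

Step 3
Reactants: 5 racemic (E)-4-(5-acetyl-2,4-dihydroxyphenyl)-2-hydroxy-2-methylbut-3-en-1-yl (E)-3-(4-hydroxy-3-methoxyphenyl)prop-2-enoate
Product: 7 (R)-(6-acetyl-7-hydroxy-2-methyl-2H-chromen-2-yl)methyl (E)-3-(4-hydroxy-3-methoxyphenyl)prop-2-enoate, via allyl cation ion pair 6 (not isolated)
Conditions: (R)-3,3'-bis(2,4,6-triisopropylphenyl)-1,1'-binaphthyl-2,2'-diyl N-(trifluoromethylsulfonyl)phosphoramide (5 mol %), 5 Å MS, toluene/CH2Cl2 3:1 (0.02 M), −40 °C, dark; Et3N quench at −40 °C before warming
Reagents that add atoms: none
Why: Proposed new method: catalytic enantioselective dehydrative oxa-cyclisation (intramolecular allylic etherification through a chiral contact ion pair) of a tertiary allylic alcohol that carries no aryl group at the carbinol carbon. The strong chiral Brønsted acid protonates the tertiary OH and water leaves (trapped by the sieves); the resulting cation 6 is delocalised over C2, C4 and the dihydroxyaryl ring (an O-protonated vinyl ortho-quinone methide), so the C3–C4 bond gains single-bond character and the (E)-chain can rotate into the cis arrangement needed for closure. The phosphoramide anion stays bound through a hydrogen bond to the phenol ortho to the side chain and through ion pairing with the allyl terminus, the small methyl sits in the pocket between the 3,3'-aryl groups while the long feruloyloxymethyl arm points out of it, and the phenol oxygen adds to one face of C2 as the anion takes its proton, which closes the pyran ring and sets the (R) quaternary centre. The product resists re-ionisation because its ring oxygen is para to the acetyl group. The closest known reaction types are the chiral N-triflylphosphoramide-catalysed intramolecular allylic substitution of aryl-stabilised 2-(3-hydroxyalkenyl)phenols to 2-aryl-2H-chromenes and the racemic acid-catalysed cyclisation of 2-(3-hydroxy-3-methylbut-1-enyl)phenols to 2,2-dimethylchromenes; new here are the non-aryl cation and the face selection between CH3 and CH2O-acyl.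

**Compound list**

1 | (E)-ferulic acid, (E)-3-(4-hydroxy-3-methoxyphenyl)prop-2-enoic acid | COc1cc(/C=C/C(=O)O)ccc1O | starting material
2 | racemic 2-methyl-2-vinyloxirane | C=CC1(C)CO1 | starting material
3 | racemic 2-hydroxy-2-methylbut-3-en-1-yl (E)-3-(4-hydroxy-3-methoxyphenyl)prop-2-enoate | COc1cc(/C=C/C(=O)OCC(C)(O)C=C)ccc1O | intermediate
4 | 1-(5-bromo-2,4-dihydroxyphenyl)ethan-1-one | CC(=O)c1cc(Br)c(O)cc1O | starting material
5 | racemic (E)-4-(5-acetyl-2,4-dihydroxyphenyl)-2-hydroxy-2-methylbut-3-en-1-yl (E)-3-(4-hydroxy-3-methoxyphenyl)prop-2-enoate | COc1cc(/C=C/C(=O)OCC(C)(O)/C=C/c2cc(C(C)=O)c(O)cc2O)ccc1O | intermediate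
6 | allyl cation (O-protonated vinyl ortho-quinone methide) formed from 5 by loss of water, paired with the chiral phosphoramide anion; C3–C4 geometry mobile | COc1cc(/C=C/C(=O)OC[C+](C)C=Cc2cc(C(C)=O)c(O)cc2O)ccc1O | intermediate
7 | (R)-(6-acetyl-7-hydroxy-2-methyl-2H-chromen-2-yl)methyl (E)-3-(4-hydroxy-3-methoxyphenyl)prop-2-enoate | COc1cc(/C=C/C(=O)OC[C@@]2(C)C=Cc3cc(C(C)=O)c(O)cc3O2)ccc1O | target

**Totals**

Total step count: 3. Longest linear sequence: 3 steps (1 → 3 → 5 → 7).

**Steps most likely to fail, with fallbacks**

Step 3 (new method) is the main risk. The catalyst may discriminate poorly between CH3 and CH2O-acyl, a racemic background closure may run through the free quinone methide, the product may racemise by re-ionisation, or the cation may eliminate to a diene. The fallback uses known chemistry, sets out from 5 and comes back at 7. Compound 5 is cyclised with pyridinium p-toluenesulfonate (10 mol %) in toluene at 50 °C, the established acid-catalysed closure of 2-(3-hydroxyalkenyl)phenols, to give racemic (6-acetyl-7-hydroxy-2-methyl-2H-chromen-2-yl)methyl (E)-3-(4-hydroxy-3-methoxyphenyl)prop-2-enoate F3. The racemate is then separated by preparative chiral SFC on an amylose tris(3,5-dimethylphenylcarbamate) phase into 7 and the (S)-(6-acetyl-7-hydroxy-2-methyl-2H-chromen-2-yl)methyl (E)-3-(4-hydroxy-3-methoxyphenyl)prop-2-enoate F4, which is set aside. All handling of 7 is done without acid and away from light.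

Step 2 is the next risk: the unprotected, electron-rich bromophenol may add slowly to palladium, and 5 may cyclise to racemic chromene if the mixture turns acidic. The fallback replaces the Heck reaction by a boron-based coupling at lower temperature, sets out from 3 and comes back at 5. Cross-metathesis of 3 with vinylboronic acid pinacol ester (second-generation Hoveyda–Grubbs catalyst (H2IMes)Cl2Ru(=CH-C6H4-2-OiPr), 5 mol %, CH2Cl2, 40 °C) gives racemic (E)-2-hydroxy-2-methyl-4-(4,4,5,5-tetramethyl-1,3,2-dioxaborolan-2-yl)but-3-en-1-yl (E)-3-(4-hydroxy-3-methoxyphenyl)prop-2-enoate F2. Suzuki–Miyaura coupling of this boronate with 4 (Pd(dppf)Cl2 3 mol %, K3PO4, dioxane/H2O, 60 °C) then gives 5.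

Step 1 is the third risk: the phenol may be alkylated, the epoxide may open at the wrong carbon (SN2' or tertiary attack), or the epoxide may oligomerise. The fallback builds the carbinol by C–C bond formation instead of epoxide opening, sets out from 1 and comes back at 3. Ferulic acid 1 is alkylated at the carboxylate only with chloroacetone (KHCO3 1.1 equiv, KI 5 mol %, DMF, 25 °C) to give 2-oxopropyl (E)-3-(4-hydroxy-3-methoxyphenyl)prop-2-enoate F1. Vinylmagnesium bromide (2.2 equiv, THF, −78 °C, cold aqueous NH4Cl quench) then adds to the ketone, the first equivalent being spent on the phenol, and gives 3.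

**Further compounds**

F1 | step 1 | 2-oxopropyl (E)-3-(4-hydroxy-3-methoxyphenyl)prop-2-enoate | COc1cc(/C=C/C(=O)OCC(C)=O)ccc1O
F2 | step 2 | racemic (E)-2-hydroxy-2-methyl-4-(4,4,5,5-tetramethyl-1,3,2-dioxaborolan-2-yl)but-3-en-1-yl (E)-3-(4-hydroxy-3-methoxyphenyl)prop-2-enoate | COc1cc(/C=C/C(=O)OCC(C)(O)/C=C/B2OC(C)(C)C(C)(C)O2)ccc1O
F3 | step 3 | racemic (6-acetyl-7-hydroxy-2-methyl-2H-chromen-2-yl)methyl (E)-3-(4-hydroxy-3-methoxyphenyl)prop-2-enoate | COc1cc(/C=C/C(=O)OCC2(C)C=Cc3cc(C(C)=O)c(O)cc3O2)ccc1O
F4 | step 3 | (S)-(6-acetyl-7-hydroxy-2-methyl-2H-chromen-2-yl)methyl (E)-3-(4-hydroxy-3-methoxyphenyl)prop-2-enoate | COc1cc(/C=C/C(=O)OC[C@]2(C)C=Cc3cc(C(C)=O)c(O)cc3O2)ccc1O
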